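# Abyssinone-IV by late twofold Stille prenylation of an enantiopure dibromoflavanone

## The problem

Abyssinone-IV (12) is a flavanone in which ring A, a benzene ring with one free hydroxyl at C7, is fused to the dihydropyranone ring C, and C2 of ring C carries ring B, a 4'-hydroxyphenyl group with a 3-methylbut-2-enyl (prenyl) chain on each of C3' and C5'. C2 (S) is the only stereocentre; it is a benzylic ether carbon β to the C4 ketone, there is no second centre to relay from, and it must be set by a catalyst. Once set it is fragile: enolisation at C3 with expulsion of the ring A phenoxide (retro-oxa-Michael), or electron push from a free 4'-phenoxide through ring B to a para-quinone methide, opens ring C and returns racemic flavanone or chalcone. The prenyl chains are the second weak point, because acid cyclises an ortho-prenyl phenol to a 2,2-dimethylchroman or adds solvent to the trisubstituted olefin, and hydrogenation is excluded. The skeleton needs only three strategic bonds: C2–C1' and the two aryl–CH2 bonds at C3' and C5'. A late twofold coupling is possible because C3' and C5' are the two positions ortho to O4' and the para position is taken by C2. Bromination directed by the 4'-phenol therefore marks exactly these two carbons, and the C–Br bonds can be exchanged for prenyl groups under neutral conditions after C2 is in place.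

## Retrosynthesis

**12 to 11 to 10 (O–H bonds).** The two phenols of 12 are traced back to an acetal on O4' (11) and, one step further, an ester on O7 (10). The ester is to be removed first with mild base while O4' is still capped, so the quinone methide channel is closed. The acetal is removed last with dilute acid, in which C2 is configurationally safe. A single kind of group on both oxygens would save a step, but it would mean either base acting on a free 4'-phenol (two esters) or a ring A no longer deactivated during bromination (two ethers). The forward steps must be cold and short in base, and dilute in acid.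

**10 to 7 and 8 (key cut).** Both aryl–CH2 bonds of 10, at C3' and C5', are cut at once, which gives dibromide 7 and two equivalents of stannane 8. The cut removes ten carbons and both acid-sensitive olefins, and 7 has no delicate feature other than C2. Direct C-prenylation of the phenol, by Friedel–Crafts alkylation or by O-prenylation and rearrangement, needs acid or heat and gives mixtures of mono- and bis-adducts and of linear and reverse isomers. Carrying the prenyl groups in on the boron partner of the ring B addition would demand a separate multistep preparation of that partner. The forward coupling must transfer the linear prenyl group twice and leave C2 untouched; neutral catalysis by zerovalent palladium on a substrate without a free phenol is chosen for the latter.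

**7 to 6 to 4 (O–C acetal bond, then two C–Br bonds).** Removing the acetal gives dibromophenol 6, and cutting both C–Br bonds gives phenol 4. The free 4'-phenol is the most electron-rich site of 4, its para position is blocked, and ring A is deactivated by the C4 acyl group and the ester on O7. No directing group has to be added or removed; the phenol that directs the bromination is then capped. The forward bromination needs exact stoichiometry and polar, non-radical conditions.

**4 to 2 and 3 (C2–C1' bond).** The bond between ring C and ring B is cut to chromone 2 and boronic acid 3. This is the only cut that creates the stereocentre while joining two flat, achiral partners. Closing ring C by oxa-Michael addition of an open-chain enone is reversible and less predictable in its enantioselectivity. Reducing a 2-arylchromone would have to distinguish C=C from C=O and the arenes. The forward reaction is an asymmetric conjugate addition catalysed by [RhCl(C2H4)2]2 and a chiral diene; it must tolerate a free phenol on the boron partner and must not open the product.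

**2 to 1 (O–acyl bond).** The pivalate is traced to 7-hydroxychromone 1. The ester is chosen over an ether because it makes the chromone a better acceptor, deactivates ring A toward bromine and survives the neutral coupling. Compounds 1, 3 and 8 are catalogue materials.

## Roads not taken

Alternative 1: alkoxy ortho-quinone methide cycloaddition.
- Cut: ring C at C3–C4 and O1–C2, giving the acetal 2-(dimethoxymethyl)-5-(triisopropylsilyloxy)phenol A3 and the ring B styrene triisopropyl[2,6-bis(3-methylbut-2-enyl)-4-vinylphenoxy]silane A2.
- Forward key step: a chiral Brønsted acid ionises A3 to a methoxy ortho-quinone methide, which adds A2 in a [4+2] sense. The product is (2S,4S)-4-methoxy-7-(triisopropylsilyloxy)-2-[4-(triisopropylsilyloxy)-3,5-bis(3-methylbut-2-enyl)phenyl]chroman A1.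
- Merits: ring C and C2 are made together from two independent fragments, no tin is used, and the linear-versus-branched question is settled on a simple arene. In convergence this road is better than the chosen one.
- Weak points: the acid catalyst meets two prenyl olefins and an electron-rich styrene, so the trisubstituted olefins of A2 compete as 2π partners and the styrene can oligomerise. Enantiocontrol of this cycloaddition for such a styrene is not established. A1 is at the wrong oxidation level: the C4 ether must be converted into the ketone, and a C4 stereocentre is made only to be destroyed.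
- Comparison: the chosen plan has the correct oxidation level from the first step, keeps acid away from the prenyl groups until the last step, and its only open selectivity is linear against branched.

Alternative 2: biomimetic folding of a reduced polyketide chain.
- Cut: O1–C8a and C4a–C5, so that rings C and A both come from the open chain (S)-4-(1-hydroxy-9,9-dimethoxy-3,5,7-trioxononyl)-2,6-bis(3-methylbut-2-enyl)phenyl acetate A5, written in its keto form.
- Forward key step: acid closes the C2 hydroxyl of A5 onto the C8a carbonyl, the unmasked C5 aldehyde condenses with C4a, and ring A aromatises. The product of this cascade is (S)-4-(7-hydroxy-4-oxochroman-2-yl)-2,6-bis(3-methylbut-2-enyl)phenyl acetate A4, the 4'-acetate of the target.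
- Merits: two rings form in one metal-free operation, the stereocentre could come from an early asymmetric aldol reaction or reduction, and A4 stands one ester cleavage from 12. In bonds formed per step this road is better.
- Weak points: the benzylic β-hydroxy ketone of A5 dehydrates or ionises in acid, which destroys C2. The tricarbonyl chain has several competing cyclisation modes. Acid again meets the prenyl groups. A5 itself is a long, sensitive construction. Taking the acetate off A4 with base would pass through the free 4'-phenoxide, the species that opens ring C.
- Comparison: ring A is a plain resorcinol-type ring that the chosen plan buys ready-made in 1, so building it de novo on the way to A4 loses on step economy and certainty. Against the two-ring cascade the chosen plan sets its stereocentre by a catalyst on a stable chromone and ends with a deprotection in dilute acid, not in base.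

Alternative 3: aryne annulation with a chiral β-hydroxy ester.
- Cut: O1–C8a and C4a–C4, giving methyl (S)-3-hydroxy-3-[4-(methoxymethoxy)-3,5-bis(3-methylbut-2-enyl)phenyl]propanoate A7 and the aryne precursor 2-chloro-4-(methoxymethoxy)-6-(trimethylsilyl)phenyl trifluoromethanesulfonate A8.
- Forward key step: fluoride unmasks a 3-chloroaryne from A8, the alkoxide of A7 adds at the carbon distal to chlorine, and the aryl anion closes onto the ester. The product is (S)-5-chloro-7-(methoxymethoxy)-2-[4-(methoxymethoxy)-3,5-bis(3-methylbut-2-enyl)phenyl]chroman-4-one A6.
- Merits: the stereocentre of A7 would come from asymmetric reduction of a β-keto ester, arguably more dependable than conjugate addition to a chromone, and the prenyl groups are installed on a simple arene. In both respects it is as good as or better than the chosen plan.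
- Weak points: a benzylic β-hydroxy ester such as A7 can undergo retro-aldol cleavage and dehydration to the cinnamate under basic fluoride. A6 is a flavanone formed in a basic medium, the very conditions that open ring C. The C5 chlorine of A6 serves only to steer regiochemistry and must be removed reductively in the presence of two olefins and an aryl ketone. A8 needs its own synthesis.
- Comparison: the chosen plan has no dehalogenation, never exposes the flavanone to basic fluoride, and uses three purchased building blocks.

Key step: step 5

Assumption: the facial preference of the catalyst formed from [RhCl(C2H4)2]2 and the chiral diene toward chromone 2 is taken to match that known for cyclic enones such as cyclohex-2-enone, which makes the (S,S)-diene the one expected to give (2S); if the opposite sense is found, the (R,R)-diene is used and nothing else changes.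

## Route

Step 1
Reactants: 1 7-hydroxychromone (7-hydroxy-4H-chromen-4-one)
Product: 2 7-(pivaloyloxy)chromone (4-oxo-4H-chromen-7-yl 2,2-dimethylpropanoate)
Conditions: PivCl (1.2 equiv), Et3N (1.5 equiv), DMAP (5 mol %), CH2Cl2, 0 °C → rt
Reagents that add atoms: pivaloyl chloride, CC(C)(C)C(Cl)=O
Why: DMAP-catalysed O-acylation of a phenol with an acid chloride; the tertiary amine does not add to C2 of the chromone. The ester makes the chromone more electrophilic and will deactivate ring A in step 3.

Step 2
Reactants: 2 7-(pivaloyloxy)chromone; 3 4-hydroxyphenylboronic acid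
Product: 4 (S)-2-(4-hydroxyphenyl)-4-oxochroman-7-yl pivalate
Conditions: 3 (2.5 equiv), [RhCl(C2H4)2]2 (2.5 mol %), (S,S)-Ph-bod* [(1S,4S)-2,5-diphenylbicyclo[2.2.2]octa-2,5-diene] (5.5 mol %), aq KOH (20 mol %), 1,4-dioxane/H2O (10:1), 30 °C
Reagents that add atoms: none
Why: Hayashi–Miyaura asymmetric conjugate addition: an aryl complex of monovalent rhodium formed by transmetalation from boron adds to C2 of the chromone, and water protonates the oxa-π-allyl rhodium enolate before it can expel the ring oxygen. C2 is set as (S) by catalyst control, the C2-symmetric diene shielding one face of the enone; only a catalytic amount of base is used, to protect the product and the ester.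

Step 3
Reactants: 4 (S)-2-(4-hydroxyphenyl)-4-oxochroman-7-yl pivalate
Product: 6 (S)-2-(3,5-dibromo-4-hydroxyphenyl)-4-oxochroman-7-yl pivalate, via 3'-monobromophenol 5 (not isolated)
Conditions: NBS (2.05 equiv, portionwise), MeCN, 0 °C, dark
Reagents that add atoms: N-bromosuccinimide, O=C1CCC(=O)N1Br
Why: Phenol-directed electrophilic aromatic bromination; the para position is blocked by C2, so both ortho carbons C3' and C5' are substituted in turn, while ring A is deactivated by the C4 acyl group and the pivalate. Exact stoichiometry and cold, dark, polar conditions keep ipso attack, C3 bromination and benzylic radical bromination out of play.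

Step 4
Reactants: 6 (S)-2-(3,5-dibromo-4-hydroxyphenyl)-4-oxochroman-7-yl pivalate
Product: 7 (S)-2-[3,5-dibromo-4-(methoxymethoxy)phenyl]-4-oxochroman-7-yl pivalate
Conditions: MOMCl (1.5 equiv), iPr2NEt (2.0 equiv), CH2Cl2, 0 °C → rt
Reagents that add atoms: chloromethyl methyl ether, COCCl
Why: O-alkylation of an acidic 2,6-dibromophenol with an α-chloro ether; the hindered amine deprotonates the phenol but not C3, and the weakly donating dibromophenoxide is trapped before it can open ring C. The acetal removes the free phenol, so that no phenoxide can form in the later coupling and ester cleavage.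

Step 5
Reactants: 7 (S)-2-[3,5-dibromo-4-(methoxymethoxy)phenyl]-4-oxochroman-7-yl pivalate; 8 tributyl(3-methylbut-2-enyl)stannane
Product: 10 (S)-2-[4-(methoxymethoxy)-3,5-bis(3-methylbut-2-enyl)phenyl]-4-oxochroman-7-yl pivalate, via monoprenylated aryl bromide 9 (not isolated)
Conditions: 8 (3.0 equiv), Pd(PPh3)4 (10 mol %), degassed DMF, 100 °C
Reagents that add atoms: none
Why: Zerovalent palladium from Pd(PPh3)4 inserts into one C–Br bond of 7, the prenyl group passes from tin to the arylpalladium bromide with loss of Bu3SnBr, and the equilibrating σ- and π-prenyl palladium species collapse by reductive elimination at the unsubstituted CH2 terminus to give 9, which enters a second identical cycle to give 10. The closest known reaction type is the Migita–Kosugi–Stille coupling of aryl bromides with prenyltributylstannane. No ring is closed and no stereocentre is made; the two new bonds are the aryl–CH2 bonds at C3' and C5'. The selectivity needed is linear against branched (1,1-dimethylallyl) coupling; it rests on the preference of the triphenylphosphine-ligated palladium for bond formation at the primary terminus, reinforced by the ortho acetal oxygen that crowds each palladated carbon. Site selectivity is fixed by the two bromine atoms. The medium is neutral and O4' is masked, so neither enolate- nor phenoxide-triggered opening of ring C should erode C2.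

Step 6
Reactants: 10 (S)-2-[4-(methoxymethoxy)-3,5-bis(3-methylbut-2-enyl)phenyl]-4-oxochroman-7-yl pivalate
Product: 11 (S)-7-hydroxy-2-[4-(methoxymethoxy)-3,5-bis(3-methylbut-2-enyl)phenyl]chroman-4-one
Conditions: K2CO3 (1.5 equiv), MeOH/THF (3:1), 0 °C; then pH 7 buffer (NaH2PO4/Na2HPO4)
Reagents that add atoms: none
Why: Base-mediated transesterification (methanolysis) of an aryl ester; the leaving group is a phenoxide para to the C4 acyl substituent, so even the hindered pivalate should fall at 0 °C. The 7-phenoxide, once formed, is conjugated with C4=O and suppresses enolisation at C3, and the capped O4' cannot trigger quinone methide formation.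

Step 7
Reactants: 11 (S)-7-hydroxy-2-[4-(methoxymethoxy)-3,5-bis(3-methylbut-2-enyl)phenyl]chroman-4-one
Product: 12 abyssinone-IV, (S)-7-hydroxy-2-[4-hydroxy-3,5-bis(3-methylbut-2-enyl)phenyl]chroman-4-one
Conditions: aq HCl (3 M), MeOH, rt
Reagents that add atoms: none
Why: Acid-catalysed cleavage of a methoxymethyl aryl ether by acetal exchange with methanol; the di-ortho-substituted aryl acetal ionises readily, so dilute acid at room temperature should suffice. Such conditions are precedented for freeing ortho-prenyl phenols without cyclisation, and C2 is configurationally stable in dilute acid.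

## Compound list

1 | 7-hydroxychromone | O=c1ccoc2cc(O)ccc12 | starting material
2 | 7-(pivaloyloxy)chromone | O=c1ccoc2cc(OC(=O)C(C)(C)C)ccc12 | intermediate
3 | 4-hydroxyphenylboronic acid | OB(O)c1ccc(O)cc1 | starting material
4 | (S)-2-(4-hydroxyphenyl)-4-oxochroman-7-yl pivalate | Oc1ccc([C@@H]2CC(=O)c3ccc(OC(=O)C(C)(C)C)cc3O2)cc1 | intermediate
5 | (S)-2-(3-bromo-4-hydroxyphenyl)-4-oxochroman-7-yl pivalate (not isolated) | Oc1ccc([C@@H]2CC(=O)c3ccc(OC(=O)C(C)(C)C)cc3O2)cc1Br | intermediate
6 | (S)-2-(3,5-dibromo-4-hydroxyphenyl)-4-oxochroman-7-yl pivalate | Oc1c(Br)cc([C@@H]2CC(=O)c3ccc(OC(=O)C(C)(C)C)cc3O2)cc1Br | intermediate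
7 | (S)-2-[3,5-dibromo-4-(methoxymethoxy)phenyl]-4-oxochroman-7-yl pivalate | COCOc1c(Br)cc([C@@H]2CC(=O)c3ccc(OC(=O)C(C)(C)C)cc3O2)cc1Br | intermediate
8 | tributyl(3-methylbut-2-enyl)stannane | CCCC[Sn](CCCC)(CCCC)CC=C(C)C | starting material
9 | (S)-2-[3-bromo-4-(methoxymethoxy)-5-(3-methylbut-2-enyl)phenyl]-4-oxochroman-7-yl pivalate (not isolated) | COCOc1c(Br)cc([C@@H]2CC(=O)c3ccc(OC(=O)C(C)(C)C)cc3O2)cc1CC=C(C)C | intermediate
10 | (S)-2-[4-(methoxymethoxy)-3,5-bis(3-methylbut-2-enyl)phenyl]-4-oxochroman-7-yl pivalate | CC(C)=CCc1cc([C@@H]2CC(=O)c3ccc(OC(=O)C(C)(C)C)cc3O2)cc(CC=C(C)C)c1OCOC | intermediate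
11 | (S)-7-hydroxy-2-[4-(methoxymethoxy)-3,5-bis(3-methylbut-2-enyl)phenyl]chroman-4-one | CC(C)=CCc1cc([C@@H]2CC(=O)c3ccc(O)cc3O2)cc(CC=C(C)C)c1OCOC | intermediate
12 | abyssinone-IV, (S)-7-hydroxy-2-[4-hydroxy-3,5-bis(3-methylbut-2-enyl)phenyl]chroman-4-one | CC(C)=CCc1cc([C@@H]2CC(=O)c3ccc(O)cc3O2)cc(CC=C(C)C)c1O | target

## Step count and risks

Total step count: 7. Longest linear sequence: 7 steps (1 to 12); 3 and 8 enter as purchased reagents.

**Step 5 (key step).** The most likely failure is transfer of the prenyl group through its γ-carbon, which would place a branched 1,1-dimethylallyl group at one or both sites. Incomplete second coupling, protodebromination and olefin migration may accompany it if transmetalation is slow next to the acetal. Fallback: from 7, the same twofold Stille coupling is run with allyltributylstannane, whose termini are equivalent, to give (S)-2-[3,5-diallyl-4-(methoxymethoxy)phenyl]-4-oxochroman-7-yl pivalate F1. Twofold olefin cross-metathesis of F1 with excess 2-methylbut-2-ene and the second-generation Grubbs catalyst (H2IMes)(PCy3)Cl2Ru=CHPh then turns each allyl group into a prenyl group and returns to the route at 10.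

**Step 2.** Protodeboronation of the electron-rich boronic acid may outrun transmetalation. Enantiomeric purity may erode if the 4'-phenoxide of 4 opens ring C in the mildly basic aqueous medium. Hydrolysis of the activated pivalate is a lesser concern. Fallback: from 2, the same conjugate addition with commercial 4-(tert-butyldimethylsilyloxy)phenylboronic acid gives (S)-2-[4-(tert-butyldimethylsilyloxy)phenyl]-4-oxochroman-7-yl pivalate F2, in which no phenoxide can form. HF·pyridine in THF at 0 °C then frees the phenol without base and returns to the route at 4.

**Step 6.** Base-induced opening of ring C (enolisation at C3 and loss of the ring A aryloxide) may compete with methanolysis before the protective 7-phenoxide has formed, giving partial racemisation or chalcone. Fallback: the ester is replaced from the outset by an acetal, so that no base is needed after C2 is set. From 1, alkylation with MOMCl/iPr2NEt gives 7-(methoxymethoxy)chromone F3. Conjugate addition of 3 as in step 2 gives (S)-2-(4-hydroxyphenyl)-7-(methoxymethoxy)chroman-4-one F4, dibromination as in step 3 gives (S)-2-(3,5-dibromo-4-hydroxyphenyl)-7-(methoxymethoxy)chroman-4-one F5, and acetal formation as in step 4 gives (S)-2-[3,5-dibromo-4-(methoxymethoxy)phenyl]-7-(methoxymethoxy)chroman-4-one F6. The twofold Stille coupling of F6 with 8 gives (S)-7-(methoxymethoxy)-2-[4-(methoxymethoxy)-3,5-bis(3-methylbut-2-enyl)phenyl]chroman-4-one F7, and dilute HCl in MeOH removes both acetals at once and returns to the route at 12. The price is a less electrophilic chromone and a ring A less deactivated toward bromine, which is why this is the reserve and not the main line.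

**Step 7.** Acid-catalysed cyclisation of a prenyl chain onto the freed O4' (2,2-dimethylchroman formation), or Markovnikov addition of methanol or water to the olefins, may set in once the acetal is gone. Fallback: a fluoride-labile group takes the place of the acetal. From 6, silylation with TIPSOTf/2,6-lutidine gives (S)-2-[3,5-dibromo-4-(triisopropylsilyloxy)phenyl]-4-oxochroman-7-yl pivalate F8. The twofold Stille coupling of F8 with 8 gives (S)-4-oxo-2-[3,5-bis(3-methylbut-2-enyl)-4-(triisopropylsilyloxy)phenyl]chroman-7-yl pivalate F9. Methanolysis as in step 6 gives (S)-7-hydroxy-2-[3,5-bis(3-methylbut-2-enyl)-4-(triisopropylsilyloxy)phenyl]chroman-4-one F10; the hindered silyl ether is expected to survive K2CO3/MeOH at 0 °C. TBAF buffered with AcOH in THF at 0 °C then removes silicon from F10 without acid and without a lasting free phenoxide, returning to the route at 12.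

## Further compounds

F1 | step 5 | (S)-2-[3,5-diallyl-4-(methoxymethoxy)phenyl]-4-oxochroman-7-yl pivalate | C=CCc1cc([C@@H]2CC(=O)c3ccc(OC(=O)C(C)(C)C)cc3O2)cc(CC=C)c1OCOC
F2 | step 2 | (S)-2-[4-(tert-butyldimethylsilyloxy)phenyl]-4-oxochroman-7-yl pivalate | CC(C)(C)[Si](C)(C)Oc1ccc([C@@H]2CC(=O)c3ccc(OC(=O)C(C)(C)C)cc3O2)cc1
F3 | step 6 | 7-(methoxymethoxy)chromone | O=c1ccoc2cc(OCOC)ccc12
F4 | step 6 | (S)-2-(4-hydroxyphenyl)-7-(methoxymethoxy)chroman-4-one | Oc1ccc([C@@H]2CC(=O)c3ccc(OCOC)cc3O2)cc1
F5 | step 6 | (S)-2-(3,5-dibromo-4-hydroxyphenyl)-7-(methoxymethoxy)chroman-4-one | Oc1c(Br)cc([C@@H]2CC(=O)c3ccc(OCOC)cc3O2)cc1Br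
F6 | step 6 | (S)-2-[3,5-dibromo-4-(methoxymethoxy)phenyl]-7-(methoxymethoxy)chroman-4-one | COCOc1c(Br)cc([C@@H]2CC(=O)c3ccc(OCOC)cc3O2)cc1Br
F7 | step 6 | (S)-7-(methoxymethoxy)-2-[4-(methoxymethoxy)-3,5-bis(3-methylbut-2-enyl)phenyl]chroman-4-one | CC(C)=CCc1cc([C@@H]2CC(=O)c3ccc(OCOC)cc3O2)cc(CC=C(C)C)c1OCOC
F8 | step 7 | (S)-2-[3,5-dibromo-4-(triisopropylsilyloxy)phenyl]-4-oxochroman-7-yl pivalate | CC(C)[Si](Oc1c(Br)cc([C@@H]2CC(=O)c3ccc(OC(=O)C(C)(C)C)cc3O2)cc1Br)(C(C)C)C(C)C
F9 | step 7 | (S)-4-oxo-2-[3,5-bis(3-methylbut-2-enyl)-4-(triisopropylsilyloxy)phenyl]chroman-7-yl pivalate | CC(C)=CCc1cc([C@@H]2CC(=O)c3ccc(OC(=O)C(C)(C)C)cc3O2)cc(CC=C(C)C)c1O[Si](C(C)C)(C(C)C)C(C)C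
F10 | step 7 | (S)-7-hydroxy-2-[3,5-bis(3-methylbut-2-enyl)-4-(triisopropylsilyloxy)phenyl]chroman-4-one | CC(C)=CCc1cc([C@@H]2CC(=O)c3ccc(O)cc3O2)cc(CC=C(C)C)c1O[Si](C(C)C)(C(C)C)C(C)C
A1 | alternative 1 | (2S,4S)-4-methoxy-7-(triisopropylsilyloxy)-2-[4-(triisopropylsilyloxy)-3,5-bis(3-methylbut-2-enyl)phenyl]chroman | CC(C)=CCc1cc([C@@H]2C[C@H](OC)c3ccc(O[Si](C(C)C)(C(C)C)C(C)C)cc3O2)cc(CC=C(C)C)c1O[Si](C(C)C)(C(C)C)C(C)C
A2 | alternative 1 | triisopropyl[2,6-bis(3-methylbut-2-enyl)-4-vinylphenoxy]silane | C=Cc1cc(CC=C(C)C)c(O[Si](C(C)C)(C(C)C)C(C)C)c(CC=C(C)C)c1
A3 | alternative 1 | 2-(dimethoxymethyl)-5-(triisopropylsilyloxy)phenol | COC(OC)c1ccc(O[Si](C(C)C)(C(C)C)C(C)C)cc1O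
A4 | alternative 2 | (S)-4-(7-hydroxy-4-oxochroman-2-yl)-2,6-bis(3-methylbut-2-enyl)phenyl acetate | CC(C)=CCc1cc([C@@H]2CC(=O)c3ccc(O)cc3O2)cc(CC=C(C)C)c1OC(C)=O
A5 | alternative 2 | (S)-4-(1-hydroxy-9,9-dimethoxy-3,5,7-trioxononyl)-2,6-bis(3-methylbut-2-enyl)phenyl acetate | CC(C)=CCc1cc([C@@H](O)CC(=O)CC(=O)CC(=O)CC(OC)OC)cc(CC=C(C)C)c1OC(C)=O
A6 | alternative 3 | (S)-5-chloro-7-(methoxymethoxy)-2-[4-(methoxymethoxy)-3,5-bis(3-methylbut-2-enyl)phenyl]chroman-4-one | CC(C)=CCc1cc([C@@H]2CC(=O)c3c(Cl)cc(OCOC)cc3O2)cc(CC=C(C)C)c1OCOC
A7 | alternative 3 | methyl (S)-3-hydroxy-3-[4-(methoxymethoxy)-3,5-bis(3-methylbut-2-enyl)phenyl]propanoate | CC(C)=CCc1cc([C@@H](O)CC(=O)OC)cc(CC=C(C)C)c1OCOC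
A8 | alternative 3 | 2-chloro-4-(methoxymethoxy)-6-(trimethylsilyl)phenyl trifluoromethanesulfonate | COCOc1cc(Cl)c(OS(=O)(=O)C(F)(F)F)c([Si](C)(C)C)c1
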